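The two halves of the target are the same 3β-hydroxy-4,4,10-trimethyl-trans-decalin (onocerane numbering: ring A = C1–C5 and C10, ring B = C5–C10). One enone (C8=O, exocyclic C9=C11) is therefore dimerised reductively through C11, and one C8 ketone of the twofold-symmetric diketone is methylenated. Ring A is closed in one pot on a monocyclic ring B silyl enol ether that carries a CMe2CO2Me group on C5: the C10 enolate adds to phenyl vinyl sulfone (C1–C10) and the C2 sulfonyl carbanion acylates the C3 ester (C2–C3). The step exploits C10 as α-carbon of a temporary C9 ketone, which later supplies C11 and, by allylic oxidation, the C8 carbonyl.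

Key step: step 2

Remark on the chemistry: the oxazaborolidinium ion of step 1 is assumed to show with 1 the facial preference that gives the (1R) product; if the opposite face is attacked, the mirror-image catalyst is used and nothing else changes.

Remark on names: bicyclic compounds carry onocerane locants of the keto half (C11 is the carbon on C9); the C10 methyl is β. Where a stereocentre is epimerisable and later removed (C2 in 7 and 8, C8 in 11), it is left undefined in the SMILES.

Step 1
Reactants: 1 2-methylcyclohex-2-en-1-one; 2 1-methoxy-2-methyl-1-(trimethylsilyloxy)prop-1-ene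
Product: 3 methyl 2-methyl-2-[(1R)-2-methyl-3-(trimethylsilyloxy)cyclohex-2-en-1-yl]propanoate
Conditions: (S)-3,3-diphenyl-1-(2-methylphenyl)tetrahydro-1H,3H-pyrrolo[1,2-c][1,3,2]oxazaborole·HNTf2 (20 mol %), Ph3PO (25 mol %), toluene, −20 °C; non-aqueous work-up (pentane, Et3N-deactivated silica)
Reagents that add atoms: none
Why: Catalytic enantioselective Mukaiyama–Michael addition: the cationic oxazaborolidine activates the enone and shields one face of the β-carbon (C5), so the ketene acetal sets C5 as drawn, and silyl transfer to oxygen leaves the C9–C10 enol ether regiodefined for step 2.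

Step 2
Reactants: 3 methyl 2-methyl-2-[(1R)-2-methyl-3-(trimethylsilyloxy)cyclohex-2-en-1-yl]propanoate; 4 phenyl vinyl sulfone
Product: 7 2-(phenylsulfonyl)-4,4,10β-trimethyl-5α-decalin-3,9-dione, via potassium enolate 5 (not isolated), via Michael adduct 6 (not isolated)
Conditions: KOtBu (1.05 equiv), THF, −20 °C; 4 (1.05 equiv), −78 → 0 °C; KOtBu (2.2 equiv), 0 → 40 °C; AcOH quench
Reagents that add atoms: none
Why: KOtBu cleaves the O–Si bond of 3 and releases the C9/C10 potassium enolate 5 regiospecifically; this adds through C10 to phenyl vinyl sulfone (C1–C10), and the α-sulfonyl carbanion at C2 of 6, regenerated by the excess base, acylates the C3 methyl ester on C4 (C2–C3), after which the expelled methoxide deprotonates the β-keto sulfone and pulls the sequence to one product. The closest known reaction types are the Michael addition of ketone enolates to vinyl sulfones and the Dieckmann-type acylation of sulfonyl carbanions by esters, together a Michael-initiated ring closure and formally a [4+2] annulation. Ring A is closed by 6-exo-trig attack of the C2 carbanion on the ester carbonyl. The new quaternary centre C10 is set in the Michael step, where the sulfone approaches the enolate face anti to the tert-alkyl group on the neighbouring C5; this places C1 trans to C4 and the methyl cis to it, which is the trans ring fusion, while C2 is epimerisable and is removed in step 4. The step needs reaction at C10 and not at C8, which the defined enol ether from step 1 secures, and closure at the ester by C2 only, which is secured because this closure alone gives an enolisable β-keto sulfone as thermodynamic sink (acylation by a C8 enolate would give a bridged diketone that cannot enolise and reverts).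

Step 3
Reactants: 7 2-(phenylsulfonyl)-4,4,10β-trimethyl-5α-decalin-3,9-dione
Product: 8 9-methylene-2-(phenylsulfonyl)-4,4,10β-trimethyl-5α-decalin-3-one
Conditions: Ph3PCH3Br (4 equiv), KOtBu (4 equiv), toluene, 90 °C
Reagents that add atoms: methyltriphenylphosphonium bromide, C[P+](c1ccccc1)(c1ccccc1)c1ccccc1.[Br-]
Why: Wittig methylenation under hindered-ketone conditions: the first equivalent of ylide deprotonates the β-keto sulfone, whose enolate masks C3, so only the C9 carbonyl is olefinated and supplies C11.

Step 4
Reactants: 8 9-methylene-2-(phenylsulfonyl)-4,4,10β-trimethyl-5α-decalin-3-one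
Product: 9 9-methylene-4,4,10β-trimethyl-5α-decalin-3-one
Conditions: SmI2 (2.5 equiv), THF/MeOH, −78 °C
Reagents that add atoms: none
Why: Reductive desulfonylation of an α-sulfonyl ketone by two single-electron transfers (samarium enolate, protonated by MeOH); the isolated alkene and the C3 ketone should not be reduced at −78 °C without HMPA.

Step 5
Reactants: 9 9-methylene-4,4,10β-trimethyl-5α-decalin-3-one
Product: 10 9-methylene-4,4,10β-trimethyl-5α-decalin-3β-ol
Conditions: NaBH4, MeOH, 0 °C
Reagents that add atoms: none
Why: Hydride reduction of the 4,4-dimethyl-3-ketone: axial attack on the α-face, away from the axial 4β-methyl group, should give the equatorial 3β-alcohol, the usual outcome for 3-oxo-4,4-dimethyl-5α-decalins.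

Step 6
Reactants: 10 9-methylene-4,4,10β-trimethyl-5α-decalin-3β-ol
Product: 11 9-methylene-4,4,10β-trimethyl-5α-decalin-3β,8-diol
Conditions: SeO2 (0.5 equiv), t-BuOOH (3 equiv), CH2Cl2, 23 °C
Reagents that add atoms: selenium dioxide, O=[Se]=O (oxygen carrier); tert-butyl hydroperoxide, CC(C)(C)OO (stoichiometric oxygen source)
Why: Riley allylic oxidation (ene reaction, then [2,3]-sigmatropic shift): C8 is the only allylic CH2 because C10 is quaternary, so oxygen enters at C8 with the exocyclic alkene retained; the C8 configuration is erased in step 7.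

Step 7
Reactants: 11 9-methylene-4,4,10β-trimethyl-5α-decalin-3β,8-diol
Product: 12 3β-hydroxy-9-methylene-4,4,10β-trimethyl-5α-decalin-8-one
Conditions: activated MnO2 (excess), CH2Cl2, 23 °C; used at once
Reagents that add atoms: none
Why: MnO2 oxidises only the allylic C8 alcohol (the saturated C3 alcohol is inert) and gives the α-methylene ketone.

Step 8
Reactants: 12 3β-hydroxy-9-methylene-4,4,10β-trimethyl-5α-decalin-8-one (two molecules)
Product: 13 1,2-bis(3β-hydroxy-4,4,10β-trimethyl-8-oxo-5α-decalin-9β-yl)ethane
Conditions: SmI2 (1.1 equiv per enone), HMPA (4 equiv), t-BuOH (1 equiv), THF, −78 → 0 °C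
Reagents that add atoms: none
Why: Reductive hydrodimerisation of an enone: SmI2/HMPA forms the ketyl radical anion, which couples at the unhindered exocyclic β-carbon C11, and the two samarium enolates are protonated on the α-face anti to the axial C10 methyl, which sets 9α-H in both halves; a single enantiomer of 12 can only give the twofold-symmetric diketone.

Step 9
Reactants: 13 1,2-bis(3β-hydroxy-4,4,10β-trimethyl-8-oxo-5α-decalin-9β-yl)ethane
Product: 14 26-nor-8-oxo-α-onocerin
Conditions: Zn, CH2Br2, TiCl4 (reagent pre-formed in THF, about 1 equiv beyond what the two hydroxyl groups consume), CH2Cl2, 0 → 23 °C, stopped at partial conversion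
Reagents that add atoms: dibromomethane, BrCBr
Why: Lombardo–Takai methylenation is non-basic, tolerates free hydroxyl groups and should not epimerise C9; the two C8 ketones are equivalent and remote, so mono-olefination is statistical, and 14 is separated from recovered 13 (recycled) and from doubly methylenated material.

Compound list
1 | 2-methylcyclohex-2-en-1-one | CC1=CCCCC1=O | starting material
2 | 1-methoxy-2-methyl-1-(trimethylsilyloxy)prop-1-ene | COC(O[Si](C)(C)C)=C(C)C | starting material
3 | methyl 2-methyl-2-[(1R)-2-methyl-3-(trimethylsilyloxy)cyclohex-2-en-1-yl]propanoate | COC(=O)C(C)(C)[C@@H]1CCCC(O[Si](C)(C)C)=C1C | intermediate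
4 | phenyl vinyl sulfone | C=CS(=O)(=O)c1ccccc1 | starting material
5 | potassium enolate (C9–O, C9=C10) of methyl 2-methyl-2-[(1R)-2-methyl-3-oxocyclohexyl]propanoate | COC(=O)C(C)(C)[C@@H]1CCCC([O-])=C1C.[K+] | intermediate
6 | methyl 2-methyl-2-[(1R,2S)-2-methyl-3-oxo-2-[2-(phenylsulfonyl)ethyl]cyclohexyl]propanoate (formed as its potassium salt) | COC(=O)C(C)(C)[C@@H]1CCCC(=O)[C@@]1(C)CCS(=O)(=O)c1ccccc1 | intermediate
7 | 2-(phenylsulfonyl)-4,4,10β-trimethyl-5α-decalin-3,9-dione (trans-fused; C2 epimers) | O=C1CCC[C@H]2C(C)(C)C(=O)C(S(=O)(=O)c3ccccc3)C[C@]12C | intermediate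
8 | 9-methylene-2-(phenylsulfonyl)-4,4,10β-trimethyl-5α-decalin-3-one (C2 epimers) | C=C1CCC[C@H]2C(C)(C)C(=O)C(S(=O)(=O)c3ccccc3)C[C@]12C | intermediate
9 | 9-methylene-4,4,10β-trimethyl-5α-decalin-3-one | C=C1CCC[C@H]2C(C)(C)C(=O)CC[C@]12C | intermediate
10 | 9-methylene-4,4,10β-trimethyl-5α-decalin-3β-ol | C=C1CCC[C@H]2C(C)(C)[C@@H](O)CC[C@]12C | intermediate
11 | 9-methylene-4,4,10β-trimethyl-5α-decalin-3β,8-diol (C8 epimers) | C=C1C(O)CC[C@H]2C(C)(C)[C@@H](O)CC[C@]12C | intermediate
12 | 3β-hydroxy-9-methylene-4,4,10β-trimethyl-5α-decalin-8-one | C=C1C(=O)CC[C@H]2C(C)(C)[C@@H](O)CC[C@]12C | intermediate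
13 | 1,2-bis(3β-hydroxy-4,4,10β-trimethyl-8-oxo-5α-decalin-9β-yl)ethane (9α-H in both halves) | O=C1CC[C@H]2C(C)(C)[C@@H](O)CC[C@]2(C)[C@H]1CC[C@H]1C(=O)CC[C@H]2C(C)(C)[C@@H](O)CC[C@]12C | intermediate
14 | 26-nor-8-oxo-α-onocerin | C=C1CC[C@H]2C(C)(C)[C@@H](O)CC[C@]2(C)[C@H]1CC[C@H]1C(=O)CC[C@H]2C(C)(C)[C@@H](O)CC[C@]12C | target

Total step count: 9. Longest linear sequence: 9 steps (from 1).

Steps most likely to fail

Step 2 (key step). Acylation of the hindered α,α-dimethyl ester may be slow, so that the sulfonyl carbanion is lost to proton transfer and to further addition to the vinyl sulfone. The enolate may also equilibrate to C8, or close reversibly through oxygen onto the ester. The fallback sets out from 3 and changes the ring-closing electrophile. Reduction with i-Bu2AlH (CH2Cl2, −78 °C) gives 2-methyl-2-[(1R)-2-methyl-3-(trimethylsilyloxy)cyclohex-2-en-1-yl]propanal F6. The same KOtBu and phenyl vinyl sulfone sequence then ends with addition of the C2 sulfonyl carbanion to the non-enolisable and far more electrophilic aldehyde, which gives 3-hydroxy-2-(phenylsulfonyl)-4,4,10β-trimethyl-5α-decalin-9-one F7. Oxidation with Dess–Martin periodinane comes back to the route at 7.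

Step 8. A second electron transfer and protonation may outrun the coupling (plain conjugate reduction of the enone), or the samarium enolate may add to unreacted enone and start oligomerisation. The statistical step 9 also costs material. The fallback sets out from 12 and joins two different halves. Conjugate addition of PhSeH (catalytic Et3N, CH2Cl2) gives 3β-hydroxy-9β-(phenylselanylmethyl)-4,4,10β-trimethyl-5α-decalin-8-one F8. Lombardo–Takai methylenation (Zn, CH2Br2, TiCl4) of its C8 ketone gives 8-methylene-9β-(phenylselanylmethyl)-4,4,10β-trimethyl-5α-decalin-3β-ol F9. The primary C11 radical generated from it with (Me3Si)3SiH and AIBN (benzene, 80 °C) adds to the exocyclic methylene of a second equivalent of 12 (Giese addition), and the α-keto radical takes hydrogen on the α-face. This comes back to the route at 14 without passing through 13.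

Step 1. Facial discrimination or turnover may be poor with the α-methyl enone, and a silyl-cation background reaction may erode the selectivity. The fallback sets out from 1 and takes the C5 configuration from a reagent-controlled reduction and a chirality transfer:
- CBS reduction ((R)-1-methyl-3,3-diphenyltetrahydro-1H,3H-pyrrolo[1,2-c][1,3,2]oxazaborole, BH3·SMe2), which by the usual model should give (S)-2-methylcyclohex-2-en-1-ol F1.
- Acylation with isobutyryl chloride (pyridine) to (S)-2-methylcyclohex-2-en-1-yl 2-methylpropanoate F2.
- Ireland–Claisen rearrangement (LiN(i-Pr)2, Me3SiCl, THF, −78 → 60 °C), which moves the stereocentre suprafacially from C9–O to the new C4–C5 bond and gives 2-methyl-2-[(1R)-2-methylcyclohex-2-en-1-yl]propanoic acid F3.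
- Esterification (Me3SiCHN2, MeOH) to methyl 2-methyl-2-[(1R)-2-methylcyclohex-2-en-1-yl]propanoate F4.
- Hydroboration (BH3·SMe2), with boron at C9, and direct oxidation of the borane with pyridinium chlorochromate (C5H5NH[CrO3Cl]) to methyl 2-methyl-2-[(1R)-2-methyl-3-oxocyclohexyl]propanoate F5.
- Thermodynamic silylation (Me3SiI, (Me3Si)2NH, CH2Cl2), which comes back to the route at 3.

Further compounds
F1 | step 1 | (S)-2-methylcyclohex-2-en-1-ol | O[C@H]1CCCC=C1C
F2 | step 1 | (S)-2-methylcyclohex-2-en-1-yl 2-methylpropanoate | CC(C)C(=O)O[C@H]1CCCC=C1C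
F3 | step 1 | 2-methyl-2-[(1R)-2-methylcyclohex-2-en-1-yl]propanoic acid | OC(=O)C(C)(C)[C@@H]1CCCC=C1C
F4 | step 1 | methyl 2-methyl-2-[(1R)-2-methylcyclohex-2-en-1-yl]propanoate | COC(=O)C(C)(C)[C@@H]1CCCC=C1C
F5 | step 1 | methyl 2-methyl-2-[(1R)-2-methyl-3-oxocyclohexyl]propanoate (C2 epimers of the ring) | COC(=O)C(C)(C)[C@@H]1CCCC(=O)C1C
F6 | step 2 | 2-methyl-2-[(1R)-2-methyl-3-(trimethylsilyloxy)cyclohex-2-en-1-yl]propanal | O=CC(C)(C)[C@@H]1CCCC(O[Si](C)(C)C)=C1C
F7 | step 2 | 3-hydroxy-2-(phenylsulfonyl)-4,4,10β-trimethyl-5α-decalin-9-one (C2 and C3 epimers) | O=C1CCC[C@H]2C(C)(C)C(O)C(S(=O)(=O)c3ccccc3)C[C@]12C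
F8 | step 8 | 3β-hydroxy-9β-(phenylselanylmethyl)-4,4,10β-trimethyl-5α-decalin-8-one | O=C1CC[C@H]2C(C)(C)[C@@H](O)CC[C@]2(C)[C@H]1C[Se]c1ccccc1
F9 | step 8 | 8-methylene-9β-(phenylselanylmethyl)-4,4,10β-trimethyl-5α-decalin-3β-ol | C=C1CC[C@H]2C(C)(C)[C@@H](O)CC[C@]2(C)[C@H]1C[Se]c1ccccc1
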